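The only ring of the target is the benzene ring. With Ar1 bearing the CH2C(=O)C19H39 chain and Ar3/Ar5 the hydroxyls, it is one H2 away from a 5-substituted cyclohexane-1,3-dione in which Ar1 is sp3 and lies β to both carbonyl carbons Ar3 and Ar5.
Endgame in reverse: target ⇒ resorcinol with the side-chain C2 ketone masked as a dioxolane ⇒ masked 5-substituted cyclohexane-1,3-dione (dehydrogenation) ⇒ its Ar6 methyl ester (saponification, loss of CO2).
Key disconnection: Ar4–Ar5 (Dieckmann) and Ar1–Ar6 (Michael) ⇒ dimethyl malonate (Ar5, Ar6) + (E)-enone CH3C(=O)CH=CHCH2C(OCH2CH2O)C19H39 (Ar4, Ar3, Ar2, Ar1).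
Enone ⇒ acetonyl ylide + β-ketal aldehyde ⇒ methyl 3-oxodocosanoate ⇒ icosanoic acid + Meldrum's acid.
Ring order: the dioxolane (protecting ring) first, then the carbocycle as a saturated dione, then its aromatization, and last the removal of the dioxolane.

Key step: step 7

Remark on the chemistry: the acyl Meldrum's acid and all cyclohexane-1,3-diones are strongly enolized. The diones are drawn as keto tautomers. Their sp3 ring centres are racemic and vanish on aromatization, and the target has no stereocentre.

Step 1
Reactants: 1 icosanoic acid; 2 Meldrum's acid (2,2-dimethyl-1,3-dioxane-4,6-dione)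
Product: 3 5-(1-hydroxyicosylidene)-2,2-dimethyl-1,3-dioxane-4,6-dione (enol form of 5-icosanoyl Meldrum's acid)
Conditions: DCC (1.1 equiv), DMAP (1.2 equiv), CH2Cl2, 0 °C to rt
Reagents that add atoms: none
Why: Carbodiimide/DMAP activation (Steglich type) makes the fatty acid an acyl donor that C-acylates the very acidic methylene of Meldrum's acid, and the product rests as its hydrogen-bonded enol, which prevents a second acylation.

Step 2
Reactants: 3 5-(1-hydroxyicosylidene)-2,2-dimethyl-1,3-dioxane-4,6-dione
Product: 4 methyl 3-oxodocosanoate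
Conditions: MeOH, reflux
Reagents that add atoms: methanol, CO
Why: Methanolysis of an acyl Meldrum's acid with loss of acetone and CO2 is the standard two-carbon homologation of a carboxylic acid to a β-keto ester.

Step 3
Reactants: 4 methyl 3-oxodocosanoate
Product: 5 methyl 2-(2-nonadecyl-1,3-dioxolan-2-yl)acetate
Conditions: HOCH2CH2OH (5 equiv), p-TsOH·H2O (cat.), toluene, reflux, Dean–Stark
Reagents that add atoms: ethylene glycol, OCCO
Why: Acid-catalysed ketalization with azeotropic removal of water is routine for β-keto esters, because only the ketone carbonyl forms a cyclic ketal and the ester stays untouched.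

Step 4
Reactants: 5 methyl 2-(2-nonadecyl-1,3-dioxolan-2-yl)acetate
Product: 6 2-(2-nonadecyl-1,3-dioxolan-2-yl)ethan-1-ol
Conditions: LiAlH4, THF, 0 °C to rt; H2O/aq NaOH work-up
Reagents that add atoms: none
Why: LiAlH4 reduction of an ester to the primary alcohol runs at a temperature where the long-chain substrate stays dissolved, and the dioxolane is inert to hydride and to the basic work-up.

Step 5
Reactants: 6 2-(2-nonadecyl-1,3-dioxolan-2-yl)ethan-1-ol
Product: 7 2-(2-nonadecyl-1,3-dioxolan-2-yl)acetaldehyde
Conditions: Dess–Martin periodinane, pyridine, CH2Cl2, 0 °C to rt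
Reagents that add atoms: none
Why: The Dess–Martin oxidation stops at the aldehyde at room temperature, and the pyridine buffer takes up the acetic acid released, so neither acid-induced ketal loss nor base-induced β-elimination of a ketal oxygen from the enolizable aldehyde is expected.

Step 6
Reactants: 7 2-(2-nonadecyl-1,3-dioxolan-2-yl)acetaldehyde; 8 1-(triphenylphosphoranylidene)propan-2-one
Product: 9 (E)-5-(2-nonadecyl-1,3-dioxolan-2-yl)pent-3-en-2-one
Conditions: CH2Cl2, reflux (40 °C), freshly prepared 7
Reagents that add atoms: none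
Why: Wittig olefination with a carbonyl-stabilized ylide passes through the trans-oxaphosphetane and should therefore give the E-enone, and the ylide is too weakly basic to enolize 7 or to open its ketal.

Step 7
Reactants: 9 (E)-5-(2-nonadecyl-1,3-dioxolan-2-yl)pent-3-en-2-one; 10 dimethyl malonate
Product: 12 methyl 2,4-dioxo-6-[(2-nonadecyl-1,3-dioxolan-2-yl)methyl]cyclohexane-1-carboxylate (racemic epimerizable mixture), via malonate Michael adduct 11 (not isolated)
Conditions: 10 (1.3 equiv), NaOMe (1.1 equiv), MeOH–THF, 0 °C to rt, then reflux; cold aq AcOH to pH 5, extraction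
Reagents that add atoms: none
Why: Sodium dimethyl malonate, made with less NaOMe than malonate so that no free methoxide is present during the addition stage, attacks the enone β-carbon of 9 (future Ar1) in a Michael addition that forms Ar1–Ar6 and gives keto diester 11; at reflux 11 equilibrates through its terminal methyl-ketone enolate (future Ar4), which is acylated by one malonate ester carbonyl (future Ar5) with loss of methoxide, forming Ar4–Ar5. The closest known reaction type is the classical malonate Michael–Dieckmann annulation of 3-alken-2-ones to 6-alkyl-2,4-dioxocyclohexanecarboxylates, the standard entry to 5-alkylresorcinols. The single ring closes in the favoured 6-(enolendo)-exo-trig mode, since the enolate C=C (Ar3=Ar4) lies inside the forming ring and the ester C=O outside it, whereas the internal enolate at Ar2 could only give a four-membered ring. The two new sp3 centres (ring C6 = Ar1 and ring C1 = Ar6) form without control as a racemate, C1 equilibrating by enolization, and neither matters because both become sp2 in step 9. The step needs 1,4- rather than 1,2-attack, which the soft doubly stabilized carbanion secures, and it needs addition to win over γ-deprotonation of 9, which would deconjugate the enone or open the dioxolane by E1cB loss of a ketal oxygen. Both leaks are reversible (the tethered alkoxide can add back to the dienone), whereas 12 leaves every equilibrium as its stabilized dione enolate, so the mixture should drain toward 12.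

Step 8
Reactants: 12 methyl 2,4-dioxo-6-[(2-nonadecyl-1,3-dioxolan-2-yl)methyl]cyclohexane-1-carboxylate
Product: 14 5-[(2-nonadecyl-1,3-dioxolan-2-yl)methyl]cyclohexane-1,3-dione, via beta-keto acid 13 (not isolated)
Conditions: 2 M aq NaOH, MeOH–THF, reflux; then AcOH to pH 5–6, 50 °C until gas evolution ends
Reagents that add atoms: none
Why: Saponification leaves the base-stable dioxolane untouched, and after acidification only to pH 5–6 the β-keto acid 13 decarboxylates through the usual cyclic transition state on mild warming, a window in which specific-acid hydrolysis of a dialkyl ketone dioxolane should still be slow.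

Step 9
Reactants: 14 5-[(2-nonadecyl-1,3-dioxolan-2-yl)methyl]cyclohexane-1,3-dione
Product: 15 5-[(2-nonadecyl-1,3-dioxolan-2-yl)methyl]benzene-1,3-diol
Conditions: 10% Pd/C (5 mol % Pd), K2CO3 (0.2 equiv), ethylene (1 atm), N,N-dimethylacetamide, 110 °C
Reagents that add atoms: none
Why: Pd/C-catalysed transfer dehydrogenation of cyclohexane-1,3-diones to resorcinols removes H2 across Ar1–Ar2, the resulting dienone tautomerizes irreversibly to the phenol, ethylene takes up the hydrogen so that it cannot reduce a second dione molecule, and the mildly basic water-free medium spares the dioxolane.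

Step 10
Reactants: 15 5-[(2-nonadecyl-1,3-dioxolan-2-yl)methyl]benzene-1,3-diol
Product: 16 1-(3,5-dihydroxyphenyl)henicosan-2-one (target)
Conditions: 1 M aq HCl, THF, 40 °C
Reagents that add atoms: water, O
Why: Acid-catalysed ketal hydrolysis frees the C2 ketone under conditions too mild for resorcinol–ketone condensation, and the meta hydroxyls cannot reach the carbonyl to form a cyclic hemiketal.

Compound list
1 | icosanoic acid | CCCCCCCCCCCCCCCCCCCC(=O)O | starting material
2 | Meldrum's acid (2,2-dimethyl-1,3-dioxane-4,6-dione) | CC1(C)OC(=O)CC(=O)O1 | starting material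
3 | 5-(1-hydroxyicosylidene)-2,2-dimethyl-1,3-dioxane-4,6-dione | CCCCCCCCCCCCCCCCCCCC(O)=C1C(=O)OC(C)(C)OC1=O | intermediate
4 | methyl 3-oxodocosanoate | CCCCCCCCCCCCCCCCCCCC(=O)CC(=O)OC | intermediate
5 | methyl 2-(2-nonadecyl-1,3-dioxolan-2-yl)acetate | COC(=O)CC1(CCCCCCCCCCCCCCCCCCC)OCCO1 | intermediate
6 | 2-(2-nonadecyl-1,3-dioxolan-2-yl)ethan-1-ol | OCCC1(CCCCCCCCCCCCCCCCCCC)OCCO1 | intermediate
7 | 2-(2-nonadecyl-1,3-dioxolan-2-yl)acetaldehyde | O=CCC1(CCCCCCCCCCCCCCCCCCC)OCCO1 | intermediate
8 | 1-(triphenylphosphoranylidene)propan-2-one | CC(=O)C=P(c1ccccc1)(c1ccccc1)c1ccccc1 | starting material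
9 | (E)-5-(2-nonadecyl-1,3-dioxolan-2-yl)pent-3-en-2-one | CC(=O)/C=C/CC1(CCCCCCCCCCCCCCCCCCC)OCCO1 | intermediate
10 | dimethyl malonate | COC(=O)CC(=O)OC | starting material
11 | dimethyl 2-[1-(2-nonadecyl-1,3-dioxolan-2-yl)-4-oxopentan-2-yl]propanedioate (racemic, not isolated) | COC(=O)C(C(=O)OC)C(CC(C)=O)CC1(CCCCCCCCCCCCCCCCCCC)OCCO1 | intermediate
12 | methyl 2,4-dioxo-6-[(2-nonadecyl-1,3-dioxolan-2-yl)methyl]cyclohexane-1-carboxylate (racemic, epimerizable) | COC(=O)C1C(=O)CC(=O)CC1CC1(CCCCCCCCCCCCCCCCCCC)OCCO1 | intermediate
13 | 2,4-dioxo-6-[(2-nonadecyl-1,3-dioxolan-2-yl)methyl]cyclohexane-1-carboxylic acid (racemic, not isolated) | OC(=O)C1C(=O)CC(=O)CC1CC1(CCCCCCCCCCCCCCCCCCC)OCCO1 | intermediate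
14 | 5-[(2-nonadecyl-1,3-dioxolan-2-yl)methyl]cyclohexane-1,3-dione | O=C1CC(=O)CC(CC2(CCCCCCCCCCCCCCCCCCC)OCCO2)C1 | intermediate
15 | 5-[(2-nonadecyl-1,3-dioxolan-2-yl)methyl]benzene-1,3-diol | Oc1cc(O)cc(CC2(CCCCCCCCCCCCCCCCCCC)OCCO2)c1 | intermediate
16 | 1-(3,5-dihydroxyphenyl)henicosan-2-one | CCCCCCCCCCCCCCCCCCCC(=O)Cc1cc(O)cc(O)c1 | target

Total step count: 10
Longest linear sequence: 10 steps (from icosanoic acid 1 to 16)

Steps most likely to fail

First, step 7. γ-Deprotonation of enone 9 may run faster than conjugate addition. Deconjugation and E1cB opening of the dioxolane would then feed side reactions of the acceptor before the malonate is attached, and slow ring closure of the poorly soluble adduct is a second concern. The fallback builds the same ring from the complementary pair of partners, with an enoate acceptor whose γ-hydrogens are far less acidic and a less basic nucleophile.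
- It sets out from aldehyde 7. Wittig olefination with methyl (triphenylphosphoranylidene)acetate (CH2Cl2, rt) should give methyl (E)-4-(2-nonadecyl-1,3-dioxolan-2-yl)but-2-enoate F1.
- Methyl acetoacetate and NaOMe in MeOH–THF at reflux should then add to the enoate to give dimethyl 2-acetyl-3-[(2-nonadecyl-1,3-dioxolan-2-yl)methyl]pentanedioate F2.
- The acetyl methyl enolate of this adduct closes onto the distal ester in the same pot, the classical acetoacetate–enoate route to dihydroresorcinol carboxylates.
- The ring closure delivers 12 itself, where the route is rejoined.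

Second, step 9. Three processes are at risk: the chelating dione enolate may block the palladium surface, hydrogen may pass to a second dione molecule instead of ethylene (disproportionation), and the acidic dione may promote thermal loss of the ketal. The fallback replaces catalytic dehydrogenation by enol silane formation and hydride abstraction.
- It sets out from 14. TMSCl/Et3N (CH2Cl2, 0 °C) should give 5-[(2-nonadecyl-1,3-dioxolan-2-yl)methyl]-3-(trimethylsilyloxy)cyclohex-2-en-1-one F3.
- Kinetic α′-deprotonation with LDA and trapping with TMSCl (THF, −78 to −40 °C) should give 1,3-bis(trimethylsilyloxy)-5-[(2-nonadecyl-1,3-dioxolan-2-yl)methyl]cyclohexa-1,3-diene F4.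
- DDQ with 2,4,6-collidine in toluene at rt should abstract hydride from the doubly oxygen-stabilized diene and give 2-[3,5-bis(trimethylsilyloxy)benzyl]-2-nonadecyl-1,3-dioxolane F5.
- Catalytic K2CO3 in MeOH removes the silyl groups, and the route is rejoined at 15.

Third, step 8. The dioxolane may be hydrolysed prematurely during the warm, weakly acidic decarboxylation stage, and saponification of the enolate-shielded ester may be sluggish. The fallback uses an ester that is removed under neutral conditions.
- It sets out from enone 9. The annulation is run with dibenzyl malonate and sodium benzyloxide (NaH + BnOH) in THF at reflux. It should pass through dibenzyl 2-[1-(2-nonadecyl-1,3-dioxolan-2-yl)-4-oxopentan-2-yl]propanedioate F6.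
- Ring closure should give benzyl 2,4-dioxo-6-[(2-nonadecyl-1,3-dioxolan-2-yl)methyl]cyclohexane-1-carboxylate F7.
- Hydrogenolysis (H2, 1 atm, 10% Pd/C, EtOAc–THF, rt) should release acid 13 without aqueous acid.
- Warming the filtered solution to 50 °C should expel CO2, and the route is rejoined at 14.

Further compounds
F1 | step 7 | methyl (E)-4-(2-nonadecyl-1,3-dioxolan-2-yl)but-2-enoate | COC(=O)/C=C/CC1(CCCCCCCCCCCCCCCCCCC)OCCO1
F2 | step 7 | dimethyl 2-acetyl-3-[(2-nonadecyl-1,3-dioxolan-2-yl)methyl]pentanedioate (racemic diastereomer mixture) | COC(=O)CC(CC1(CCCCCCCCCCCCCCCCCCC)OCCO1)C(C(C)=O)C(=O)OC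
F3 | step 9 | 5-[(2-nonadecyl-1,3-dioxolan-2-yl)methyl]-3-(trimethylsilyloxy)cyclohex-2-en-1-one (racemic) | C[Si](C)(C)OC1=CC(=O)CC(CC2(CCCCCCCCCCCCCCCCCCC)OCCO2)C1
F4 | step 9 | 1,3-bis(trimethylsilyloxy)-5-[(2-nonadecyl-1,3-dioxolan-2-yl)methyl]cyclohexa-1,3-diene (racemic) | C[Si](C)(C)OC1=CC(O[Si](C)(C)C)=CC(CC2(CCCCCCCCCCCCCCCCCCC)OCCO2)C1
F5 | step 9 | 2-[3,5-bis(trimethylsilyloxy)benzyl]-2-nonadecyl-1,3-dioxolane | C[Si](C)(C)Oc1cc(O[Si](C)(C)C)cc(CC2(CCCCCCCCCCCCCCCCCCC)OCCO2)c1
F6 | step 8 | dibenzyl 2-[1-(2-nonadecyl-1,3-dioxolan-2-yl)-4-oxopentan-2-yl]propanedioate (racemic) | O=C(OCc1ccccc1)C(C(=O)OCc1ccccc1)C(CC(C)=O)CC1(CCCCCCCCCCCCCCCCCCC)OCCO1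
F7 | step 8 | benzyl 2,4-dioxo-6-[(2-nonadecyl-1,3-dioxolan-2-yl)methyl]cyclohexane-1-carboxylate (racemic, epimerizable) | O=C(OCc1ccccc1)C1C(=O)CC(=O)CC1CC1(CCCCCCCCCCCCCCCCCCC)OCCO1
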